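**Retrosynthetic overview**

1. The C7–C8 bond of the octenone chain (methyl-bearing alkene carbon to furfuryl CH2) is made second to last, in a Pd-catalysed annulative coupling of alkenyl iodide 16 with (Z)-2-methylpent-2-en-4-yn-1-ol 21. The same operation builds the furan (O1–C2 closure, 5-exo-dig, then aromatization); MOM removal follows.
2. Enabling feature: the linking CH2 lies between furan C2 (bonded to the ring oxygen) and an sp2 alkene carbon. CH2 and furan C2 can therefore be the two carbons of a terminal alkyne, O1–C5 a cis allylic alcohol and C3=C4(Me) a Z-alkene, so an acyclic enynol replaces a furfuryl organometallic.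
3. Aryl ketone: Weinreb amide 12 plus the aryl Grignard from bis-MOM 4-bromoresorcinol. C3 quaternary centre: Ir-catalysed asymmetric allylic alkylation of dimethyl malonate with the trisubstituted allylic carbonate 8, then Krapcho.
4. Carbonate 8: E-alkenyl iodide by hydrozirconation–iodination of pent-3-yn-1-ol, acetylide extension, 2E-allylic alcohol by Zr-catalysed carboalumination/formaldehyde.
5. Rings: the benzene ring is bought (4-bromoresorcinol); the furan ring is formed in step 14; there is no other ring.

Key step: step 14

Assumption: in step 6 the enantiomer of the phosphoramidite ligand is chosen so that malonate attacks the face of the (allyl)iridium intermediate that gives (S)-10 (the descriptor becomes R after decarboxylation only because CIP priorities change); if the sense of induction is opposite, the antipodal ligand is used.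

**Route**

Step 1
Reactants: 1 pent-3-yn-1-ol
Product: 3 (E)-4-iodopent-3-en-1-ol, via alkenylzirconocene chloride 2 (not isolated)
Conditions: Cp2Zr(H)Cl (2.5 equiv), THF, rt → 45 °C; then I2, 0 °C
Reagents that add atoms: iodine, II
Why: Hydrozirconation–iodination: Zr–H adds syn across the alkyne (the first equivalent is consumed as the O–Zr alkoxide), excess reagent with gentle warming should equilibrate zirconium to the less hindered methyl-bearing carbon, and iodinolysis with retention should give the E-iodide.

Step 2
Reactants: 3 (E)-4-iodopent-3-en-1-ol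
Product: 4 (E)-2,5-diiodopent-2-ene
Conditions: PPh3, I2, imidazole, CH2Cl2, 0 °C → rt
Reagents that add atoms: iodine, II
Why: Appel-type iodination by SN2 displacement at the primary carbinol; the alkenyl iodide is inert and the alkene geometry is untouched.

Step 3
Reactants: 4 (E)-2,5-diiodopent-2-ene
Product: 5 (E)-6-iodohept-5-en-1-yne
Conditions: lithium acetylide–ethylenediamine complex (1.5 equiv), DMSO, 10 °C → rt
Reagents that add atoms: lithium acetylide–ethylenediamine complex, [Li]C#C.NCCN
Why: SN2 alkylation of acetylide at the primary sp3 iodide in a dipolar aprotic solvent; the sp2 C–I bond does not react, and the low temperature should hold back E2 elimination to the diene.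

Step 4
Reactants: 5 (E)-6-iodohept-5-en-1-yne
Product: 7 (2E,6E)-7-iodo-3-methylocta-2,6-dien-1-ol, via alkenyldimethylalane 6 (not isolated)
Conditions: Me3Al (2.5 equiv), Cp2ZrCl2 (0.2 equiv), CH2Cl2, 0 °C → rt; then (CH2O)n, THF, 0 °C → rt; aq. Rochelle salt
Reagents that add atoms: trimethylaluminium, C[Al](C)C; paraformaldehyde (as formaldehyde), C=O
Why: Zr-catalysed methylalumination of the terminal alkyne (Negishi carboalumination) adds Me and Al syn with Al on the terminus, and hydroxymethylation of the alkenylalane with retention should give the 2E-allylic alcohol; n-BuLi is avoided so the alkenyl iodide is not exchanged.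

Step 5
Reactants: 7 (2E,6E)-7-iodo-3-methylocta-2,6-dien-1-ol
Product: 8 methyl [(2E,6E)-7-iodo-3-methylocta-2,6-dien-1-yl] carbonate
Conditions: ClCO2Me, pyridine, CH2Cl2, 0 °C
Reagents that add atoms: methyl chloroformate, COC(=O)Cl
Why: Acylation of a primary allylic alcohol with a chloroformate gives the carbonate leaving group needed for allyl-metal chemistry.

Step 6
Reactants: 8 methyl [(2E,6E)-7-iodo-3-methylocta-2,6-dien-1-yl] carbonate; 9 dimethyl malonate
Product: 10 dimethyl 2-[(3S,6E)-7-iodo-3-methylocta-1,6-dien-3-yl]propanedioate
Conditions: [Ir(cod)Cl]2 (2 mol%), BINOL-derived chiral phosphoramidite (4 mol%), TBD (10 mol%), NaHMDS, ZnI2, THF, rt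
Reagents that add atoms: none
Why: Ir-catalysed asymmetric allylic alkylation, known for (E)-β,β-disubstituted allylic carbonates with dialkyl malonates: the zinc malonate attacks the more substituted terminus of the (allyl)iridium intermediate (branched product), and the chiral ligand controls the face and so sets the quaternary centre.

Step 7
Reactants: 10 dimethyl 2-[(3S,6E)-7-iodo-3-methylocta-1,6-dien-3-yl]propanedioate
Product: 11 methyl (3R,6E)-3-ethenyl-7-iodo-3-methyloct-6-enoate
Conditions: LiCl, H2O, DMSO, 140 °C
Reagents that add atoms: none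
Why: Krapcho dealkoxycarbonylation (chloride demethylates one ester, the carboxylate loses CO2); the quaternary centre bears no acidic hydrogen and cannot epimerize.

Step 8
Reactants: 11 methyl (3R,6E)-3-ethenyl-7-iodo-3-methyloct-6-enoate
Product: 12 (3R,6E)-3-ethenyl-7-iodo-N-methoxy-N,3-dimethyloct-6-enamide
Conditions: MeNH(OMe)·HCl (1.5 equiv), i-PrMgCl (3.0 equiv), THF, −20 °C → 0 °C
Reagents that add atoms: N,O-dimethylhydroxylamine hydrochloride, CNOC.Cl
Why: Weinreb amide formation by aminolysis of the ester with the chloromagnesium amide; at −20 °C i-PrMgCl is consumed by the amine salt faster than it can exchange with the unactivated alkenyl iodide.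

Step 9
Reactants: 13 4-bromobenzene-1,3-diol
Product: 14 1-bromo-2,4-bis(methoxymethoxy)benzene
Conditions: MOMCl (2.5 equiv), i-Pr2NEt, CH2Cl2, 0 °C → rt
Reagents that add atoms: chloromethyl methyl ether, COCCl
Why: O-alkylation of both phenols gives base- and Grignard-stable acetal ethers.

Step 10
Reactants: 12 (3R,6E)-3-ethenyl-7-iodo-N-methoxy-N,3-dimethyloct-6-enamide; 14 1-bromo-2,4-bis(methoxymethoxy)benzene
Product: 16 (3R,6E)-1-[2,4-bis(methoxymethoxy)phenyl]-3-ethenyl-7-iodo-3-methyloct-6-en-1-one, via arylmagnesium bromide 15 (not isolated)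
Conditions: 14, Mg turnings, BrCH2CH2Br (cat.), THF, 40 °C, solution decanted from excess Mg; then 12, THF, 0 °C → rt; aq. NH4Cl
Reagents that add atoms: none
Why: Weinreb ketone synthesis: the aryl Grignard adds once to give a chelated tetrahedral intermediate that releases the ketone only on work-up, and aryl Grignard reagents do not exchange with unactivated alkenyl iodides under these conditions.

Step 11
Reactants: 17 prop-2-yn-1-ol
Product: 19 (Z)-3-iodo-2-methylprop-2-en-1-ol, via cyclic alkenylmagnesium alkoxide 18 (not isolated)
Conditions: MeMgBr (2.3 equiv), CuI (10 mol%), THF, −10 °C → rt; then I2, −10 °C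
Reagents that add atoms: methylmagnesium bromide, C[Mg]Br; iodine, II
Why: Alkoxide-directed Cu-catalysed anti-carbomagnesiation puts the methyl on C2 and holds magnesium cis to CH2O in a five-membered chelate, so iodinolysis with retention should give the Z-iodide.

Step 12
Reactants: 19 (Z)-3-iodo-2-methylprop-2-en-1-ol
Product: 20 (Z)-2-methyl-5-(trimethylsilyl)pent-2-en-4-yn-1-ol
Conditions: ethynyltrimethylsilane, PdCl2(PPh3)2 (2 mol%), CuI (4 mol%), Et3N, THF, rt
Reagents that add atoms: ethynyltrimethylsilane, C#C[Si](C)(C)C
Why: Sonogashira coupling of an alkenyl iodide proceeds with retention of alkene geometry, and the silyl cap prevents cyclization and double coupling.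

Step 13
Reactants: 20 (Z)-2-methyl-5-(trimethylsilyl)pent-2-en-4-yn-1-ol
Product: 21 (Z)-2-methylpent-2-en-4-yn-1-ol
Conditions: K2CO3 (0.2 equiv), MeOH, 0 °C; used promptly as a concentrated solution (volatile)
Reagents that add atoms: none
Why: Base-catalysed methanolysis of the C(sp)–Si bond, mild and short enough that base-induced cycloisomerization of the Z-enynol should not set in.

Step 14
Reactants: 16 (3R,6E)-1-[2,4-bis(methoxymethoxy)phenyl]-3-ethenyl-7-iodo-3-methyloct-6-en-1-one; 21 (Z)-2-methylpent-2-en-4-yn-1-ol
Product: 23 (3R,6E)-1-[2,4-bis(methoxymethoxy)phenyl]-3-ethenyl-3,7-dimethyl-8-(4-methylfuran-2-yl)oct-6-en-1-one, via 2-ylidene-2,5-dihydrofuran 22 (not isolated)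
Conditions: Pd(PPh3)4 (5 mol%), Cs2CO3 (2 equiv), 21 (1.5 equiv, slow addition), DMF, 50 °C; aq. NH4Cl work-up
Reagents that add atoms: none
Why: Proposed new method: Pd(0) inserts into the C–I bond of 16 with retention, the alkenyl–Pd(II) species binds the terminal alkyne of 21, the cis allylic hydroxyl (assisted by carbonate) attacks the internal alkyne carbon anti to palladium, and C–C reductive elimination joins the former alkyne terminus to C7 to give trienyl ether 22. In the flask (or on the mildly acidic work-up) 22 should aromatize by protonation at the exocyclic enol-ether carbon, which gives a cation stabilized by the ring oxygen and the C4 methyl, followed by loss of H-5, so that this carbon becomes the furfuryl CH2 of 23. The closest known reaction types are the Pd(0)-catalysed cyclization–coupling of 2-propargyl-1,3-dicarbonyl enolates and of 4-alkyn-1-olates with aryl or vinyl halides and triflates, and the Pd(II)-catalysed cycloisomerization and carbonylation of (Z)-2-en-4-yn-1-ols to 2-substituted furans; new here is a plain Z-enynol as O-nucleophile combined with an alkenyl iodide. The furan closes at O1–C2 in a 5-exo-dig mode; no stereocentre is formed, the C3 centre is remote and untouched, and the 6E geometry is carried over from the iodide because oxidative addition and reductive elimination retain configuration. The step needs cyclization–coupling to win over direct alkynylation of the C–H terminus, over uncoupled cycloisomerization to 2,4-dimethylfuran and over Heck reaction at the vinyl group; copper- and amine-free carbonate conditions, the Z-alkene that holds the OH within reach of the alkyne, slow addition of excess 21 and the placement of palladium trans to the tether carrying the vinyl group (intramolecular Heck closure is geometrically impossible) should secure this. Kinetic α-protonation of the dienol ether should give the skipped 1,4-diene and not the furan-conjugated isomer, and aromatization should make it irreversible under these mild conditions.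

Step 15
Reactants: 23 (3R,6E)-1-[2,4-bis(methoxymethoxy)phenyl]-3-ethenyl-3,7-dimethyl-8-(4-methylfuran-2-yl)oct-6-en-1-one
Product: 24 (3R,6E)-1-(2,4-dihydroxyphenyl)-3-ethenyl-3,7-dimethyl-8-(4-methylfuran-2-yl)oct-6-en-1-one
Conditions: p-TsOH·H2O (0.2 equiv), MeOH, 30 °C, short contact; NaHCO3 quench
Reagents that add atoms: none
Why: Acid-catalysed transacetalization of both aryl MOM ethers to methanol; acyl-substituted phenols are good leaving groups, so mild acid that the 2,4-dialkylfuran and the skipped diene should tolerate is expected to suffice, and no stereocentre is involved.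

**Compound list**

1 | pent-3-yn-1-ol | CC#CCCO | starting material
2 | (E)-alkenylzirconocene chloride of 1, O-zirconated (formed in the flask) | C/C(=C\CCO[Zr](Cl)(C1C=CC=C1)C1C=CC=C1)[Zr](Cl)(C1C=CC=C1)C1C=CC=C1 | intermediate
3 | (E)-4-iodopent-3-en-1-ol | C/C(I)=C\CCO | intermediate
4 | (E)-2,5-diiodopent-2-ene | C/C(I)=C\CCI | intermediate
5 | (E)-6-iodohept-5-en-1-yne | C#CCC/C=C(\C)I | intermediate
6 | dimethyl[(1E,5E)-6-iodo-2-methylhepta-1,5-dien-1-yl]alumane (formed in the flask) | C[Al](C)/C=C(\C)CC/C=C(\C)I | intermediate
7 | (2E,6E)-7-iodo-3-methylocta-2,6-dien-1-ol | OC/C=C(\C)CC/C=C(\C)I | intermediate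
8 | methyl [(2E,6E)-7-iodo-3-methylocta-2,6-dien-1-yl] carbonate | COC(=O)OC/C=C(\C)CC/C=C(\C)I | intermediate
9 | dimethyl malonate | COC(=O)CC(=O)OC | starting material
10 | dimethyl 2-[(3S,6E)-7-iodo-3-methylocta-1,6-dien-3-yl]propanedioate | C=C[C@](C)(CC/C=C(\C)I)C(C(=O)OC)C(=O)OC | intermediate
11 | methyl (3R,6E)-3-ethenyl-7-iodo-3-methyloct-6-enoate | C=C[C@](C)(CC/C=C(\C)I)CC(=O)OC | intermediate
12 | (3R,6E)-3-ethenyl-7-iodo-N-methoxy-N,3-dimethyloct-6-enamide | C=C[C@](C)(CC/C=C(\C)I)CC(=O)N(C)OC | intermediate
13 | 4-bromobenzene-1,3-diol | Oc1ccc(Br)c(O)c1 | starting material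
14 | 1-bromo-2,4-bis(methoxymethoxy)benzene | COCOc1ccc(Br)c(OCOC)c1 | intermediate
15 | [2,4-bis(methoxymethoxy)phenyl]magnesium bromide (formed in the flask) | COCOc1ccc([Mg]Br)c(OCOC)c1 | intermediate
16 | (3R,6E)-1-[2,4-bis(methoxymethoxy)phenyl]-3-ethenyl-7-iodo-3-methyloct-6-en-1-one | C=C[C@](C)(CC/C=C(\C)I)CC(=O)c1ccc(OCOC)cc1OCOC | intermediate
17 | prop-2-yn-1-ol | C#CCO | starting material
18 | 4-methyl-2,5-dihydro-1,2-oxamagnesole, the cyclic alkenylmagnesium alkoxide (formed in the flask) | CC1=C[Mg]OC1 | intermediate
19 | (Z)-3-iodo-2-methylprop-2-en-1-ol | OC/C(C)=C\I | intermediate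
20 | (Z)-2-methyl-5-(trimethylsilyl)pent-2-en-4-yn-1-ol | OC/C(C)=C\C#C[Si](C)(C)C | intermediate
21 | (Z)-2-methylpent-2-en-4-yn-1-ol | OC/C(C)=C\C#C | intermediate
22 | (3R,6E)-1-[2,4-bis(methoxymethoxy)phenyl]-3-ethenyl-3,7-dimethyl-8-[(2E)-4-methylfuran-2(5H)-ylidene]oct-6-en-1-one (formed in the flask) | C=C[C@](C)(CC/C=C(\C)/C=C1\C=C(C)CO1)CC(=O)c1ccc(OCOC)cc1OCOC | intermediate
23 | (3R,6E)-1-[2,4-bis(methoxymethoxy)phenyl]-3-ethenyl-3,7-dimethyl-8-(4-methylfuran-2-yl)oct-6-en-1-one | C=C[C@](C)(CC/C=C(\C)Cc1cc(C)co1)CC(=O)c1ccc(OCOC)cc1OCOC | intermediate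
24 | (3R,6E)-1-(2,4-dihydroxyphenyl)-3-ethenyl-3,7-dimethyl-8-(4-methylfuran-2-yl)oct-6-en-1-one | C=C[C@](C)(CC/C=C(\C)Cc1cc(C)co1)CC(=O)c1ccc(O)cc1O | target

**Step count and risks**

Total step count: 15. Longest linear sequence: 11 steps (steps 1–8, 10, 14, 15); step 9 and steps 11–13 are side branches.

Steps most likely to fail:

1. Step 14 (Proposed new method). The alkenylpalladium intermediate may alkynylate the terminal C–H instead of triggering oxypalladation, the enynol may cycloisomerize without coupling, or the C6=C7 bond may migrate into conjugation during aromatization. The fallback uses known chemistry, sets out from 16 and returns at 23. Commercial 4-methylfuran-2-carbaldehyde would be reduced (NaBH4, MeOH, 0 °C) to (4-methylfuran-2-yl)methanol F1. F1 would be converted with SOCl2/pyridine in Et2O at −20 °C into 2-(chloromethyl)-4-methylfuran F2, used cold and unpurified. Zinc dust/LiCl in THF would turn F2 into [(4-methylfuran-2-yl)methyl]zinc chloride F3. Negishi coupling of F3 with 16 (Pd(OAc)2/SPhos, THF, rt) should give 23 with retention of the E geometry; the ketone tolerates the benzylic-type zinc reagent.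

2. Step 6. Ionization of the hindered carbonate may be slow, attack may go to the unsubstituted terminus (linear product), or facial selectivity at the quaternary centre may be poor. The fallback sets out from 7 and returns at 11. Johnson–Claisen rearrangement of 7 (trimethyl orthoacetate, propionic acid cat., 140 °C) should give racemic methyl (6E)-3-ethenyl-7-iodo-3-methyloct-6-enoate F4; the [3,3] shift builds the same vinyl-bearing quaternary carbon without a catalyst. The enantiomers of F4 would then be separated by preparative chromatography on a chiral stationary phase to supply 11.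

3. Step 15. Acid may open or oligomerize the furan, or move the C6=C7 bond into conjugation, before both acetals are cleaved. The fallback sets out from 16 and returns at 24 by reversing the order of events. The MOM groups would be cleaved on 16 (HCl, MeOH, 40 °C; no furan present) to give (3R,6E)-1-(2,4-dihydroxyphenyl)-3-ethenyl-7-iodo-3-methyloct-6-en-1-one F5. F5 would then undergo the annulative coupling with 21 under the step 14 conditions with one extra equivalent of Cs2CO3. The 4-phenoxide is a weak nucleophile and the 2-OH is hydrogen-bonded to the ketone, so the reaction should pass through the phenolic ylidene-dihydrofuran (3R,6E)-1-(2,4-dihydroxyphenyl)-3-ethenyl-3,7-dimethyl-8-[(2E)-4-methylfuran-2(5H)-ylidene]oct-6-en-1-one F6 (not isolated) and give 24 directly.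

**Further compounds**

F1 | step 14 | (4-methylfuran-2-yl)methanol | Cc1coc(CO)c1
F2 | step 14 | 2-(chloromethyl)-4-methylfuran | Cc1coc(CCl)c1
F3 | step 14 | [(4-methylfuran-2-yl)methyl]zinc chloride | Cc1coc(C[Zn]Cl)c1
F4 | step 6 | methyl (6E)-3-ethenyl-7-iodo-3-methyloct-6-enoate, racemate | C=CC(C)(CC/C=C(\C)I)CC(=O)OC
F5 | step 15 | (3R,6E)-1-(2,4-dihydroxyphenyl)-3-ethenyl-7-iodo-3-methyloct-6-en-1-one | C=C[C@](C)(CC/C=C(\C)I)CC(=O)c1ccc(O)cc1O
F6 | step 15 | (3R,6E)-1-(2,4-dihydroxyphenyl)-3-ethenyl-3,7-dimethyl-8-[(2E)-4-methylfuran-2(5H)-ylidene]oct-6-en-1-one | C=C[C@](C)(CC/C=C(\C)/C=C1\C=C(C)CO1)CC(=O)c1ccc(O)cc1O
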